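How far does Q go in a flask charged with 50 µM of E, and how long are its chains?

| flask | Q | E | remark | time |
|---|---|---|---|---|
| winter | 2 mM (fed, over 0.80 s) | 70 µM | run made earlier |  |
| spring | 2 mM (fed, over 0.80 s) | 110 µM | run made earlier |  |
| flask | 2.0 mM (fed, over 0.80 s) | 50 µM |  | 12 min |

| run | time / min | L / % | Q / % |
|---|---|---|---|
| winter | 1.00 | 78.5 | 20.6 |
| winter | 3.00 | 79.9 | 18.7 |
| winter | 6.00 | 80.2 | 18.9 |
| winter | 8.00 | 80.4 | 19.0 |
| winter | 12.0 | 79.9 | 19.0 |
| spring | 1.00 | 83.5 | 15.9 |
| spring | 3.00 | 85.1 | 13.9 |
| spring | 6.00 | 85.5 | 13.9 |
| spring | 8.00 | 84.8 | 14.3 |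
| spring | 12.0 | 85.2 | 14.2 |

(each reading ± 0.3 percentage points)

- the average divides the monomer in chains by the number of chains begun, living and dead together
- steps under discussion: 2 E -> G; Q + X -> L + X; L + X -> Q + X; Q + E -> X + L; X + Q -> J
- the earlier runs do not show the number of chains; that part of a forecast is a guess

* average number of monomer units in a chain (chains begun, living or dead) at 12 min
* part of the Q that has reacted at 12 min

In the winter run Q reads 18.7% at 3.00 min and 19.0% at 12.0 min; in the spring run it reads 13.9% and 14.2%. Both runs stand still within the scatter, but at different levels. So we count how many times Q was halved by 12 min: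

winter: 2.40 halvings; spring: 2.82 halvings

The bench rule says that, with the charge and feed of Q held, halvings go with the charge of E. Applied from winter, it gives our flask 1.71 halvings, so 69.4% reacted. But the rule stops working inside the runs themselves: from winter to spring the halvings grow by a factor 1.18, less than the factor 1.57 on E. The two runs do give a slope, the halvings gained per doubling of E:

slope = 0.644 halvings per doubling

flask, as we reckon it: 2.08 halvings, so an estimate of 76.4% reacted

The runs do not show the number of chains, so we give no chain length of our own.

The forecast says a chain length of 100 and 72% reacted, holding that “the catalyst dies before the reaction finishes”; our figure for the part reacted stands above it.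

The flask gives a chain length of 102 and 75.5% reacted. E is the limiting reagent, with 0% of it left at 12.0 min against 25% of Q.

    2 E → G (k = 24000 /M/s)
    Q + X → L + X, rate k2*[X]*[Q] (k = 12000 /M/s)
    L + X → Q + X, rate k3*[X] as long as [L] is above zero (k = 2.30 /s)
    Q + E → X + L (k = 320 /M/s)
    X + Q → J (k = 97.0 /M/s)

The flask's result amounts to 2.03 halvings, against the 2.08 reckoned. Now take a neighbouring flask with 0.012 mM of E, its Q and time as in the first. Its charge lies 2.54 doublings below winter, so the slope gives it 0.757 halvings and leaves 59.2% of its Q. That neighbouring flask ends with 59.2% of its Q left and 40.8% reacted.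

The earlier runs and the new flask come from a simulation for substances that don't exist; the scatter is artificial.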